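**Strategy.** Everything rests on cutting the C1–C10 bond, the one bond shared by the oxirane and the ten-membered carbocycle. C1 lies next to the C2=C3–C4=C5 (Z,Z)-diene and can carry a sulfonium ylide; C10, with its C14 methyl and its oxygen, is a latent methyl ketone. One intramolecular sulfur-ylide epoxidation therefore closes the carbocycle and the oxirane and sets C1 and C10. Its precursor is a trans-γ-butyrolactone (C6/C7 from an Evans aldol, C8 from an asymmetric methallylboration) carrying a dienyl tetrahydrothiophenium arm on C6 and a β-silyloxy methyl ketone arm on C7. The C11 methylene and the epoxy ester are added afterwards.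

Key step: step 14

Remark: germacrane numbering of the target is used for all intermediates (C1–C10 ring carbons, C11/C12 lactone carbons, C13 exocyclic methylene, C14 methyl on C10, C15 methyl on C4). CIP descriptors in the names change along the route where only substituent priorities change, not the geometry.

Step 1
Reactants: 1 (S)-4-benzyl-1,3-oxazolidin-2-one; 2 methyl 4-chloro-4-oxobutanoate
Product: 4 (S)-4-benzyl-3-(4-methoxy-4-oxobutanoyl)-1,3-oxazolidin-2-one, via N-lithio oxazolidinone 3 (not isolated)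
Conditions: n-BuLi, THF, −78 °C; then 2, −78 → 0 °C
Reagents that add atoms: none
Why: N-acylation of the lithiated auxiliary by the acid chloride (standard loading of an Evans oxazolidinone); no stereocentre is formed.

Step 2
Reactants: 5 but-2-yn-1-ol
Product: 7 (Z)-3-iodobut-2-en-1-ol, via cyclic alkenylalanate 6 (not isolated)
Conditions: NaAlH2(OCH2CH2OMe)2, THF, 0 °C → rt; then I2, THF, −78 → 0 °C
Reagents that add atoms: iodine, II
Why: Hydroxyl-directed trans-hydroalumination places aluminium on C3 cis to the CH2O group in a five-membered alanate, and iodinolysis with retention should give the Z-iodide only.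

Step 3
Reactants: 7 (Z)-3-iodobut-2-en-1-ol
Product: 8 (Z)-3-iodobut-2-enal
Conditions: MnO2, CH2Cl2, rt, dark; used at once as a solution
Reagents that add atoms: none
Why: Allylic oxidation with MnO2 under neutral conditions should keep the Z geometry; no stereocentre is formed.

Step 4
Reactants: 4 (S)-4-benzyl-3-(4-methoxy-4-oxobutanoyl)-1,3-oxazolidin-2-one; 8 (Z)-3-iodobut-2-enal
Product: 11 (4S)-4-benzyl-3-{[(2S,3S)-2-[(1Z)-2-iodoprop-1-en-1-yl]-5-oxooxolan-3-yl]carbonyl}-1,3-oxazolidin-2-one, via dibutylboron Z-enolate 9 (not isolated), via syn-aldol adduct 10 (not isolated)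
Conditions: Bu2BOTf, i-Pr2NEt, CH2Cl2, −78 → 0 °C; then 8, −78 → 0 °C; pH 7 buffer, H2O2, MeOH, 0 °C; then TsOH·H2O (cat.), CH2Cl2, rt
Reagents that add atoms: none
Why: Evans syn-aldol: the Z-boron enolate adds through a chair Zimmerman–Traxler transition state on the face away from the benzyl group, which should set C7 and C6 (6,7-syn) together, and acid then closes the γ-hydroxy ester to the trans-lactone without touching either centre.

Step 5
Reactants: 11 lactone imide
Product: 13 (2S,3S)-2-[(1Z)-2-iodoprop-1-en-1-yl]-5-oxooxolane-3-carboxylic acid, via peroxy acid 12 (not isolated)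
Conditions: LiOH, H2O2, THF/H2O, 0 °C; then Na2SO3; then HCl to pH 2
Reagents that add atoms: hydrogen peroxide, OO
Why: Lithium hydroperoxide cleaves the exocyclic imide carbonyl (standard auxiliary removal); any lactone opened by base recloses on acidification because only C12 can form a five-membered ring with O6, and C6/C7 are untouched.

Step 6
Reactants: 13 lactone acid
Product: 14 (4R,5S)-4-(hydroxymethyl)-5-[(1Z)-2-iodoprop-1-en-1-yl]oxolan-2-one
Conditions: BH3·SMe2, THF, 0 °C → rt; then MeOH
Reagents that add atoms: none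
Why: Borane reduces a carboxylic acid much faster than a lactone or a trisubstituted iodoalkene (chemoselective acid reduction); no stereocentre changes.

Step 7
Reactants: 14 hydroxymethyl lactone
Product: 15 (2S,3S)-2-[(1Z)-2-iodoprop-1-en-1-yl]-5-oxooxolane-3-carbaldehyde
Conditions: Dess–Martin periodinane, NaHCO3, CH2Cl2, 0 °C → rt; used at once
Reagents that add atoms: none
Why: Buffered Dess–Martin oxidation gives the aldehyde under non-basic conditions, so the epimerisable C7 centre (trans to C6, the more stable arrangement) should be kept.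

Step 8
Reactants: 15 lactone aldehyde
Product: 17 (4R,5S)-4-[(1R)-1-hydroxy-3-methylbut-3-en-1-yl]-5-[(1Z)-2-iodoprop-1-en-1-yl]oxolan-2-one, via diisopinocampheylborinate 16 (not isolated)
Conditions: (+)-Ipc2BOMe [(−)-α-pinene series], methallylMgCl, Et2O, −78 °C → rt; then 15, −78 °C; then NaBO3·4H2O, THF/H2O, rt
Reagents that add atoms: methallylmagnesium chloride, CC(=C)C[Mg]Cl
Why: Brown asymmetric methallylboration: the B-methallyl reagent of the (−)-α-pinene series should add to the re face of the aldehyde through a chair transition state and set C8 as R (7,8-anti) under reagent control, the lactone carbonyl being inert to allylboranes.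

Step 9
Reactants: 17 homoallylic alcohol
Product: 18 (4S,5S)-5-[(1Z)-2-iodoprop-1-en-1-yl]-4-[(1R)-3-methyl-1-(triethylsilyloxy)but-3-en-1-yl]oxolan-2-one
Conditions: Et3SiOTf, 2,6-lutidine, CH2Cl2, −78 °C
Reagents that add atoms: triethylsilyl triflate, CC[Si](CC)(CC)OS(=O)(=O)C(F)(F)F
Why: Silylation of the secondary alcohol blocks O8, which could otherwise attack the lactone or be lost by E1cB once the C10 ketone is present; configuration is retained.

Step 10
Reactants: 18 silyl ether
Product: 20 (4S,5S)-5-[(1Z)-2-iodoprop-1-en-1-yl]-4-[(1R)-3-oxo-1-(triethylsilyloxy)butyl]oxolan-2-one, via 1,2-diol 19 (not isolated)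
Conditions: OsO4 (cat.), NaIO4, 2,6-lutidine, dioxane/H2O, rt
Reagents that add atoms: osmium tetroxide (catalytic, oxygen replenished by periodate), O=[Os](=O)(=O)=O; sodium periodate, [Na+].[O-]I(=O)(=O)=O
Why: Lemieux–Johnson cleavage: the electron-rich 1,1-disubstituted alkene is dihydroxylated far faster than the deactivated, hindered iodoalkene, and periodate cleaves the diol to the C10 methyl ketone.

Step 11
Reactants: 20 vinyl iodide; 21 prop-2-yn-1-ol
Product: 22 (4S,5R)-5-[(1Z)-5-hydroxy-2-methylpent-1-en-3-yn-1-yl]-4-[(1R)-3-oxo-1-(triethylsilyloxy)butyl]oxolan-2-one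
Conditions: PdCl2(PPh3)2 (cat.), CuI (cat.), Et3N, THF, rt
Reagents that add atoms: none
Why: Sonogashira coupling of the vinyl iodide proceeds with retention of the C4=C5 geometry and tolerates the ketone, lactone and silyl ether; C1–C3 are added.

Step 12
Reactants: 22 enynol
Product: 23 (4S,5R)-5-[(1Z,3Z)-5-hydroxy-2-methylpenta-1,3-dien-1-yl]-4-[(1R)-3-oxo-1-(triethylsilyloxy)butyl]oxolan-2-one
Conditions: Zn dust activated with Cu(OAc)2 and AgNO3, MeOH/H2O (1:1), rt, dark
Reagents that add atoms: none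
Why: Boland reduction: activated zinc reduces only the conjugated, hydroxyl-activated triple bond by cis hydrogen transfer, which should give the 2Z double bond and leave the ketone and lactone untouched.

Step 13
Reactants: 23 (Z,Z)-dienol
Product: 25 1-[(2Z,4Z)-4-methyl-5-{(2R,3S)-5-oxo-3-[(1R)-3-oxo-1-(triethylsilyloxy)butyl]oxolan-2-yl}penta-2,4-dien-1-yl]thiolan-1-ium methanesulfonate, via dienyl mesylate 24 (not isolated)
Conditions: Ms2O, i-Pr2NEt, CH2Cl2, −40 °C; then tetrahydrothiophene (10 equiv), −40 → 0 °C; trituration, used at once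
Reagents that add atoms: methanesulfonic anhydride, CS(=O)(=O)OS(C)(=O)=O; tetrahydrothiophene, C1CCSC1
Why: O-mesylation followed by SN2 displacement by the soft sulfide in the same flask at low temperature should give the thiolanium salt before the doubly allylic mesylate can ionise; no stereocentre is formed.

Step 14
Reactants: 25 thiolanium methanesulfonate
Product: 28 (1R,6R,7S,8R,10R)-1,10-epoxy-8-(triethylsilyloxy)-13-norgermacra-2Z,4Z-dien-12,6-olide, via dienyl sulfonium ylide 26 (not isolated), via betaine 27 (not isolated)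
Conditions: Cs2CO3, MeCN/CH2Cl2, slow addition of 25 (final 1 mM), 0 °C → rt
Reagents that add atoms: none
Why: Proposed new method: carbonate removes only a doubly allylic C1 hydrogen of the sulfonium salt (far more acidic than the ketone or lactone α-hydrogens) to give ylide 26, whose C1 adds to the C10 methyl ketone to give betaine 27, and the C10 alkoxide then displaces tetrahydrothiophene from C1 with inversion, so that the C1–C10 bond and the oxirane C–O bond form in one operation. The closest known reactions are the Corey–Chaykovsky epoxidation of ketones with allylic sulfonium ylides and its intramolecular variants that close five- to seven-membered rings; use as a ten-membered macrocyclisation is the proposed extension. The carbocycle closes by 1,2-addition of C1 to the ketone carbon (10-exo-trig, helped by the two Z double bonds and the trans-lactone, which hold C1 near C10), and the oxirane closes by a 3-exo-tet displacement that needs O–C10–C1–S antiperiplanar. Both new stereocentres (C1, C10) are set under substrate control: addition of the semi-stabilised ylide is reversible, so the outcome reflects the closure rates of equilibrating betaines, and the betaine with C9–C10–C1–C2 antiperiplanar and the C14 methyl outside the ring is expected to close fastest and give the trans (1R,10R) oxirane. The step needs α-regioselectivity of the pentadienyl ylide and ketone-over-lactone chemoselectivity: only the α-adduct has the leaving group next to the alkoxide and can close irreversibly, so adducts through C3 or C5 should revert, the lactone is the less electrophilic carbonyl, no Michael acceptor is present because C13 is still absent, and high dilution suppresses ylide–sulfonium dimerisation.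

Step 15
Reactants: 28 macrocyclic epoxy lactone
Product: 32 (1R,6R,7S,8R,10R)-1,10-epoxy-8-(triethylsilyloxy)germacra-2Z,4Z,11(13)-trien-12,6-olide, via lithium lactone enolate 29 (not isolated), via Mannich base 30 (not isolated), via ammonium iodide 31 (not isolated)
Conditions: LiN(i-Pr)2, THF, −78 °C; CH2=NMe2+ I−, −78 → 0 °C; then MeI, MeOH, rt; then NaHCO3 aq., CH2Cl2, rt
Reagents that add atoms: Eschenmoser's salt (N,N-dimethylmethyleneiminium iodide), C=[N+](C)C.[I-]
Why: Mannich route to α-methylene lactones: the C11 enolate (no β-leaving group) is aminomethylated, the amine is quaternised and a Hofmann-type E1cB elimination installs C13; the C11 centre formed in 30 is destroyed on elimination.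

Step 16
Reactants: 32 silyl ether
Product: 33 (1R,6R,7R,8R,10R)-1,10-epoxy-8-hydroxygermacra-2Z,4Z,11(13)-trien-12,6-olide
Conditions: Bu4NF, AcOH (1:1), THF, 0 °C → rt
Reagents that add atoms: none
Why: Fluoride cleavage of the triethylsilyl ether buffered with AcOH, so that neither the acid-labile vinyl oxirane nor the base-labile lactone (translactonisation to O8) is disturbed; C8 keeps its configuration.

Step 17
Reactants: 34 (E)-2-methylbut-2-en-1-ol
Product: 35 [(2R,3R)-2,3-dimethyloxiran-2-yl]methanol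
Conditions: Ti(Oi-Pr)4 (cat.), D-(−)-diethyl tartrate (cat.), t-BuOOH, 4 Å MS, CH2Cl2, −20 °C
Reagents that add atoms: tert-butyl hydroperoxide, CC(C)(C)OO
Why: Sharpless asymmetric epoxidation: D-(−)-tartrate should direct oxygen to the face that gives the (2R,3R) epoxy alcohol, and the cis relationship of the two methyl groups follows from the E olefin.

Step 18
Reactants: 35 epoxy alcohol
Product: 36 (2S,3R)-2,3-dimethyloxirane-2-carboxylic acid
Conditions: RuCl3·xH2O (cat.), NaIO4, CCl4/MeCN/H2O, 0 °C → rt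
Reagents that add atoms: sodium periodate, [Na+].[O-]I(=O)(=O)=O; water, O
Why: RuO4-catalysed oxidation takes the primary alcohol to the acid and leaves the oxirane intact; the C2 descriptor changes from R to S through CIP priorities only.

Step 19
Reactants: 33 8-hydroxy lactone; 36 (2S,3R)-2,3-dimethyloxirane-2-carboxylic acid
Product: 38 (1R,6R,7R,8R,10R)-8-[(2S,3R)-2,3-dimethyloxirane-2-carbonyloxy]-1,10-epoxygermacra-2Z,4Z,11(13)-trien-12,6-olide (CNP0122107.1), via mixed anhydride 37 (not isolated)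
Conditions: 2,4,6-trichlorobenzoyl chloride, Et3N, THF, rt; then 33, DMAP, toluene, rt
Reagents that add atoms: none
Why: Yamaguchi esterification: the mixed anhydride acylates the hindered 8β-hydroxyl under DMAP catalysis with retention at C8, and the α-quaternary, non-enolisable epoxy acid cannot epimerise.

**Compound list**

1 | (S)-4-benzyl-1,3-oxazolidin-2-one | O=C1N[C@@H](Cc2ccccc2)CO1 | starting material
2 | methyl 4-chloro-4-oxobutanoate | COC(=O)CCC(Cl)=O | starting material
3 | N-lithio derivative of 1 | O=C1N([Li])[C@@H](Cc2ccccc2)CO1 | intermediate (not isolated)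
4 | (S)-4-benzyl-3-(4-methoxy-4-oxobutanoyl)-1,3-oxazolidin-2-one | COC(=O)CCC(=O)N1[C@@H](Cc2ccccc2)COC1=O | intermediate
5 | but-2-yn-1-ol | CC#CCO | starting material
6 | sodium cyclic (Z)-alkenylalanate from 5 (aluminium on C3, bound to O1) | CC1=CCO[Al-]1(OCCOC)OCCOC.[Na+] | intermediate (not isolated)
7 | (Z)-3-iodobut-2-en-1-ol | C/C(I)=C/CO | intermediate
8 | (Z)-3-iodobut-2-enal | C/C(I)=C/C=O | intermediate
9 | dibutylboron Z-enolate of 4 | COC(=O)C/C=C(\OB(CCCC)CCCC)N1[C@@H](Cc2ccccc2)COC1=O | intermediate (not isolated)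
10 | methyl (3S,4S,5Z)-3-{[(4S)-4-benzyl-2-oxo-1,3-oxazolidin-3-yl]carbonyl}-4-hydroxy-6-iodohept-5-enoate | COC(=O)C[C@@H]([C@H](O)/C=C(C)\I)C(=O)N1[C@@H](Cc2ccccc2)COC1=O | intermediate (not isolated)
11 | (4S)-4-benzyl-3-{[(2S,3S)-2-[(1Z)-2-iodoprop-1-en-1-yl]-5-oxooxolan-3-yl]carbonyl}-1,3-oxazolidin-2-one (trans-lactone) | O=C1C[C@H](C(=O)N2[C@@H](Cc3ccccc3)COC2=O)[C@@H](/C=C(C)\I)O1 | intermediate
12 | (2S,3S)-2-[(1Z)-2-iodoprop-1-en-1-yl]-5-oxooxolane-3-carboperoxoic acid | O=C1C[C@H](C(=O)OO)[C@@H](/C=C(C)\I)O1 | intermediate (not isolated)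
13 | (2S,3S)-2-[(1Z)-2-iodoprop-1-en-1-yl]-5-oxooxolane-3-carboxylic acid | O=C1C[C@H](C(=O)O)[C@@H](/C=C(C)\I)O1 | intermediate
14 | (4R,5S)-4-(hydroxymethyl)-5-[(1Z)-2-iodoprop-1-en-1-yl]oxolan-2-one | O=C1C[C@H](CO)[C@@H](/C=C(C)\I)O1 | intermediate
15 | (2S,3S)-2-[(1Z)-2-iodoprop-1-en-1-yl]-5-oxooxolane-3-carbaldehyde | O=C1C[C@H](C=O)[C@@H](/C=C(C)\I)O1 | intermediate
16 | O8-diisopinocampheylborinate of 17 | O=C1C[C@H]([C@H](OB([C@H]2C[C@H]3C[C@@H]([C@@H]2C)C3(C)C)[C@H]2C[C@H]3C[C@@H]([C@@H]2C)C3(C)C)CC(C)=C)[C@@H](/C=C(C)\I)O1 | intermediate (not isolated)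
17 | (4R,5S)-4-[(1R)-1-hydroxy-3-methylbut-3-en-1-yl]-5-[(1Z)-2-iodoprop-1-en-1-yl]oxolan-2-one | O=C1C[C@H]([C@H](O)CC(C)=C)[C@@H](/C=C(C)\I)O1 | intermediate
18 | (4S,5S)-5-[(1Z)-2-iodoprop-1-en-1-yl]-4-[(1R)-3-methyl-1-(triethylsilyloxy)but-3-en-1-yl]oxolan-2-one | O=C1C[C@H]([C@H](O[Si](CC)(CC)CC)CC(C)=C)[C@@H](/C=C(C)\I)O1 | intermediate
19 | 1,2-diol from 18 (both epimers at the carbinol carbon C10) | O=C1C[C@H]([C@H](O[Si](CC)(CC)CC)CC(C)(O)CO)[C@@H](/C=C(C)\I)O1 | intermediate (not isolated)
20 | (4S,5S)-5-[(1Z)-2-iodoprop-1-en-1-yl]-4-[(1R)-3-oxo-1-(triethylsilyloxy)butyl]oxolan-2-one | O=C1C[C@H]([C@H](O[Si](CC)(CC)CC)CC(C)=O)[C@@H](/C=C(C)\I)O1 | intermediate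
21 | prop-2-yn-1-ol | C#CCO | starting material
22 | (4S,5R)-5-[(1Z)-5-hydroxy-2-methylpent-1-en-3-yn-1-yl]-4-[(1R)-3-oxo-1-(triethylsilyloxy)butyl]oxolan-2-one | O=C1C[C@H]([C@H](O[Si](CC)(CC)CC)CC(C)=O)[C@@H](/C=C(C)\C#CCO)O1 | intermediate
23 | (4S,5R)-5-[(1Z,3Z)-5-hydroxy-2-methylpenta-1,3-dien-1-yl]-4-[(1R)-3-oxo-1-(triethylsilyloxy)butyl]oxolan-2-one | O=C1C[C@H]([C@H](O[Si](CC)(CC)CC)CC(C)=O)[C@@H](/C=C(C)\C=C/CO)O1 | intermediate
24 | methanesulfonate of 23 | O=C1C[C@H]([C@H](O[Si](CC)(CC)CC)CC(C)=O)[C@@H](/C=C(C)\C=C/COS(C)(=O)=O)O1 | intermediate (not isolated)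
25 | 1-[(2Z,4Z)-4-methyl-5-{(2R,3S)-5-oxo-3-[(1R)-3-oxo-1-(triethylsilyloxy)butyl]oxolan-2-yl}penta-2,4-dien-1-yl]thiolan-1-ium methanesulfonate | O=C1C[C@H]([C@H](O[Si](CC)(CC)CC)CC(C)=O)[C@@H](/C=C(C)\C=C/C[S+]2CCCC2)O1.CS(=O)(=O)[O-] | intermediate
26 | sulfonium ylide of 25 (carbanion at C1) | O=C1C[C@H]([C@H](O[Si](CC)(CC)CC)CC(C)=O)[C@@H](/C=C(C)\C=C/[CH-][S+]2CCCC2)O1 | intermediate (not isolated)
27 | (1S,6R,7S,8R,10R)-10-oxido-1-(thiolan-1-ium-1-yl)-8-(triethylsilyloxy)-13-norgermacra-2Z,4Z-dien-12,6-olide (betaine) | C1C(=O)O[C@@H]2/C=C(C)\C=C/[C@H]([S+]3CCCC3)[C@](C)([O-])C[C@@H](O[Si](CC)(CC)CC)[C@@H]12 | intermediate (not isolated)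
28 | (1R,6R,7S,8R,10R)-1,10-epoxy-8-(triethylsilyloxy)-13-norgermacra-2Z,4Z-dien-12,6-olide (trans-oxirane, trans-lactone, 8β-OSiEt3) | C1C(=O)O[C@@H]2/C=C(C)\C=C/[C@H]3O[C@]3(C)C[C@@H](O[Si](CC)(CC)CC)[C@@H]12 | intermediate
29 | lithium C11 enolate of 28 | C1=C(O[Li])O[C@@H]2/C=C(C)\C=C/[C@H]3O[C@]3(C)C[C@@H](O[Si](CC)(CC)CC)[C@@H]12 | intermediate (not isolated)
30 | 11-(dimethylaminomethyl) derivative of 28 (both C11 epimers) | CN(C)CC1C(=O)O[C@@H]2/C=C(C)\C=C/[C@H]3O[C@]3(C)C[C@@H](O[Si](CC)(CC)CC)[C@@H]12 | intermediate (not isolated)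
31 | 11-(trimethylammoniomethyl) iodide from 30 | C[N+](C)(C)CC1C(=O)O[C@@H]2/C=C(C)\C=C/[C@H]3O[C@]3(C)C[C@@H](O[Si](CC)(CC)CC)[C@@H]12.[I-] | intermediate (not isolated)
32 | (1R,6R,7S,8R,10R)-1,10-epoxy-8-(triethylsilyloxy)germacra-2Z,4Z,11(13)-trien-12,6-olide | C=C1C(=O)O[C@@H]2/C=C(C)\C=C/[C@H]3O[C@]3(C)C[C@@H](O[Si](CC)(CC)CC)[C@@H]12 | intermediate
33 | (1R,6R,7R,8R,10R)-1,10-epoxy-8-hydroxygermacra-2Z,4Z,11(13)-trien-12,6-olide | C=C1C(=O)O[C@@H]2/C=C(C)\C=C/[C@H]3O[C@]3(C)C[C@@H](O)[C@@H]12 | intermediate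
34 | (E)-2-methylbut-2-en-1-ol | C/C=C(\C)CO | starting material
35 | [(2R,3R)-2,3-dimethyloxiran-2-yl]methanol | OC[C@@]1(C)O[C@@H]1C | intermediate
36 | (2S,3R)-2,3-dimethyloxirane-2-carboxylic acid | OC(=O)[C@@]1(C)O[C@@H]1C | intermediate
37 | mixed anhydride of 36 with 2,4,6-trichlorobenzoic acid | O=C(OC(=O)[C@@]1(C)O[C@@H]1C)c1c(Cl)cc(Cl)cc1Cl | intermediate (not isolated)
38 | (1R,6R,7R,8R,10R)-8-[(2S,3R)-2,3-dimethyloxirane-2-carbonyloxy]-1,10-epoxygermacra-2Z,4Z,11(13)-trien-12,6-olide (CNP0122107.1) | C=C1C(=O)O[C@@H]2/C=C(C)\C=C/[C@H]3O[C@]3(C)C[C@@H](OC(=O)[C@@]3(C)O[C@@H]3C)[C@@H]12 | target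

**Step count.** Total: 19 steps. Longest linear sequence: 16 steps (5 → 7 → 8 → 11 → 13 → 14 → 15 → 17 → 18 → 20 → 22 → 23 → 25 → 28 → 32 → 33 → 38; steps 2–16 and 19).

**Steps most likely to fail**

1. Step 14 (proposed new method). The betaine may form reversibly without closing. The pentadienyl ylide may react through C3 or C5 and give a smaller carbocycle. The C2=C3 bond may isomerise in the ylide, or closure may run through the wrong betaine (cis-oxirane or the opposite face). The fallback uses known chemistry, sets out from dienol 23 and returns at 28. MnO2 oxidation of 23 should give the (2Z,4Z)-dienal F1. A SmI2-mediated keto-aldehyde pinacol macrocyclisation in THF under high dilution closes the same C1–C10 bond and should give the 1,10-diol F2, of which the (1S,10R) isomer is carried on. MsCl/Et3N at −40 °C mesylates only the secondary C1 hydroxyl to give the hydroxy mesylate F3. DBU in CH2Cl2 then lets the tertiary C10 oxygen displace the mesylate with inversion at C1 to give 28.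

2. Step 13. The doubly allylic mesylate may ionise before the sulfide attacks, which would lead to allylic transposition (sulfur on C3 or C5) or Z to E isomerisation. The fallback sets out from 23 and returns at 28. Sulfur is introduced under neutral redox-condensation conditions (PhSSPh, Bu3P, THF; Hata reaction) to give the allylic phenyl sulfide F4. S-Methylation with MeOTf and 2,6-di-tert-butylpyridine in CH2Cl2 gives the methyl(phenyl)sulfonium triflate F5. F5 is cyclised with Cs2CO3 under the conditions of step 14 to give 28, with thioanisole as the leaving group.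

3. Step 15. Iodide or methyl iodide may open the vinyl oxirane during quaternisation, or the Hofmann-type elimination may stall at the ammonium salt. The fallback sets out from 28 and returns at 32. The lithium enolate (LiN(i-Pr)2, THF, −78 °C) is trapped with monomeric formaldehyde to give the 11-hydroxymethyl lactone F6. MsCl/Et3N gives the primary mesylate F7, and DBU-induced E1cB elimination gives 32 without any alkylating agent or iodide.

**Further compounds**

F1 | step 14 | (4S,5R)-5-[(1Z,3Z)-2-methyl-5-oxopenta-1,3-dien-1-yl]-4-[(1R)-3-oxo-1-(triethylsilyloxy)butyl]oxolan-2-one | O=C1C[C@H]([C@H](O[Si](CC)(CC)CC)CC(C)=O)[C@@H](/C=C(C)\C=C/C=O)O1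
F2 | step 14 | (1S,6R,7S,8R,10R)-1,10-dihydroxy-8-(triethylsilyloxy)-13-norgermacra-2Z,4Z-dien-12,6-olide | C1C(=O)O[C@@H]2/C=C(C)\C=C/[C@H](O)[C@](C)(O)C[C@@H](O[Si](CC)(CC)CC)[C@@H]12
F3 | step 14 | 1-O-methanesulfonate of F2 | C1C(=O)O[C@@H]2/C=C(C)\C=C/[C@H](OS(C)(=O)=O)[C@](C)(O)C[C@@H](O[Si](CC)(CC)CC)[C@@H]12
F4 | step 13 | (4S,5R)-5-[(1Z,3Z)-2-methyl-5-(phenylsulfanyl)penta-1,3-dien-1-yl]-4-[(1R)-3-oxo-1-(triethylsilyloxy)butyl]oxolan-2-one | O=C1C[C@H]([C@H](O[Si](CC)(CC)CC)CC(C)=O)[C@@H](/C=C(C)\C=C/CSc2ccccc2)O1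
F5 | step 13 | S-methyl-S-phenylsulfonium triflate from F4 | O=C1C[C@H]([C@H](O[Si](CC)(CC)CC)CC(C)=O)[C@@H](/C=C(C)\C=C/C[S+](C)c2ccccc2)O1.[O-]S(=O)(=O)C(F)(F)F
F6 | step 15 | 11-(hydroxymethyl) derivative of 28 (both C11 epimers) | OCC1C(=O)O[C@@H]2/C=C(C)\C=C/[C@H]3O[C@]3(C)C[C@@H](O[Si](CC)(CC)CC)[C@@H]12
F7 | step 15 | methanesulfonate of F6 | CS(=O)(=O)OCC1C(=O)O[C@@H]2/C=C(C)\C=C/[C@H]3O[C@]3(C)C[C@@H](O[Si](CC)(CC)CC)[C@@H]12
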